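## Structural features

The target (C24H14O11, a fucofuroeckol-type phlorotannin) has four benzene rings: ring A (C5a–C9a) and ring B (C1–C4, C4a, C9b) are the two benzo rings of a dibenzofuran, ring B is fused through oxygens on C1 and C2 to ring C as a dibenzo-1,4-dioxin, and ring C carries the pendant ring D through one more ether oxygen. Ring C is pentaoxygenated: going round it one meets the ring D ether oxygen, the central dioxin oxygen (bonded to C2 of ring B), the outer dioxin oxygen (bonded to C1 of ring B), a hydroxyl, the only CH, and a second hydroxyl. The other free hydroxyls sit on C3 (ring B), on C7 and C9 (ring A) and on ring D, which is a 3,5-dihydroxyphenoxy group. There is no stereocentre, so no stereocentres stand next to each other and every selectivity question is constitutional. The seven phloroglucinol- and pyrogallol-type phenols are sensitive to air, base and oxidants and are carried as alkyl ethers until the last step. The real difficulties are the orientation of the unsymmetrical dioxin (central oxygen to C2, outer oxygen to C1, not the reverse) and the aryl–oxygen bonds at doubly ortho-oxygenated positions, above all the ring C–O–ring D ether. The key step exploits the fact that ring D is a 1,3,5-trioxygenated benzene joined to ring C only through oxygen: that oxygen is placed on ring C as an ethynyl ether, and ring D is then built around the two alkyne carbons from a 3-alkoxycyclobutenone.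

## Logic of the disconnections

34 to 33: the seven O–alkyl bonds (six methyl, one ethyl) are cut. The free polyphenol would not survive the oxidants, bases and metal catalysts used earlier, so every intermediate is a neutral ether. The forward step must cleave all alkyl aryl ethers and leave the five aryl–O–aryl linkages (ring D ether, dioxin, furan) intact.

33 to 32, 31 and 29: the C9a–C9b bond between rings A and B is cut, which opens the furan. Ring A then hangs on ring B only through the C4a oxygen, and C9b carries a triflate (32), a hydroxyl (31) or, one oxidation level back, a formyl group (29). This keeps the dibenzofuran out of all coupling steps and lets ring B be handled as a simple benzaldehyde. The forward step must close a five-membered ring at a doubly ortho-substituted triflate onto the only reachable C–H of ring A.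

29 to 28 and 27: the bond between the central ring C oxygen and C2 of ring B is cut, and the central oxygen is masked as its methoxymethyl ether. The closure is intramolecular and six-membered, so its orientation is already fixed by the other dioxin bond. The forward step needs an iodide on C2, a central oxygen that is freed only now, and no migration of ring B between the two neighbouring ring C oxygens.

27 to 20 and 25: the bond between the outer ring C oxygen and C1 of ring B is cut. In 25 this carbon bears fluorine ortho to the formyl group, so the bond can be made by nucleophilic aromatic substitution without a metal, which tolerates the crowding on both partners. The cut divides the molecule into two halves of similar size. The forward step demands that only the outer oxygen is nucleophilic: ring D is capped as a methyl ether, the central oxygen is still masked, and the outer oxygen is released from its silyl ether by fluoride in the same flask.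

25 to 23 and 24, then 22 and 21: the ring A–O–C4a ether, the C–I bond and one C–O bond are cut in turn. 21 is symmetrical, so the first substitution raises no regiochemical question, and 24 brings ring A complete. The forward steps need iodination para (not ortho) to the hydroxyl of 22 and an O-arylation that leaves iodide, fluoride and aldehyde untouched.

20 to 19: the O–CH3 bond on ring D is cut. The free phenol of 19 is the direct outcome of the ring-forming step and only needs capping.

19 to 13 and 14: ring D is taken apart into the two alkyne carbons of 13 and the four carbons of 14. The cut removes a whole ring and makes the ring C–O–ring D ether a simple phenol ether that exists before ring D does. The forward step must join the ketene derived from 14 to the alkyne with one orientation only.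

13 to 10, then 8 and 9: the two-carbon ethynyl unit is removed from the oxygen. This leads to a phenol and a C2 building block. The forward steps use strong bases, so every other oxygen of ring C must be protected and free of acidic positions.

8 to 5, 4, 2 and 1: the C–O bond made by lithiation and oxidation, the Si–O bond, the C–O bond made by aryl migration and the acetal C–O bond are cut in turn. 1 already has a hydroxyl, a formyl group and a CH exactly where the central oxygen, the outer oxygen and the ynol ether oxygen are needed, so the three contiguous oxygens are differentiated from the start. The lithiation must go to the CH next to the acetal and not to the CH between the two methoxy groups.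

## Other disconnections considered

Alternative 1: The cut runs through the dibenzofuran: the C9a–C9b bond and the furan C5a–O bond. In the forward sense 1,3,5-trimethoxybenzene A3 would add to C5 of 2-methoxy-1,4-benzoquinone A2, and the neighbouring hydroquinone hydroxyl would displace an ortho methoxy group of ring A to give 3,7,9-trimethoxydibenzofuran-2-ol A1.
- In its favour: two cheap partners, one polar operation near room temperature, and the C3 methoxy and C7/C9 pattern arrive correctly placed.
- Where it is better: for rings A and B it is clearly more economical than steps 15 to 17 of the chosen plan, which spend three operations on the same C–C bond.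
- Against it here: A1 has an oxygen on C2 and nothing on C1. C1 would still have to be oxygenated, and the dioxin would then be built from dibenzofuran oxygens onto a ring C that acts as a 1,2-dielectrophile. Ring C could no longer carry its five oxygens from the start, the ring D ether would have to be made by coupling at the most hindered oxygen, and the dioxin orientation would rest on telling apart two adjacent dibenzofuran hydroxyls.
- Comparison: structurally it solves the part the chosen plan treats least elegantly and leaves open the part the chosen plan solves. Mechanistically it is an acid-promoted conjugate addition and ipso substitution against a thermal pericyclic cascade. In overall step count the polarity reversal is expected to cost more than the short dibenzofuran synthesis saves.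

Alternative 2: The cut removes three C–C bonds of ring B (C1–C2, C3–C4, C4a–C9b) and thereby also opens the furan and the dioxin. In the forward sense a rhodium catalyst such as RhCl(PPh3)3 would trimerise the three tethered alkynyl ether units of triyne A5 to the hexa-O-methyl skeleton A4, which carries a benzyldimethylsilyl group on C3.
- In its favour: three rings and three C–C bonds in one step, far more than the single ring of the chosen key step.
- Where it is equal or better: the orientation of the dioxin is fixed by the tethers alone, without the protecting-group play of steps 12 to 14.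
- Against it here: A5 needs three ynol ethers, two of them on adjacent oxygens of a ring C that already bears ring D, and one of them aryl-substituted at carbon. The ring D ether must still be made beforehand by C–O coupling at the hindered oxygen. The silyl group on C3 needs a Tamao–Fleming-type oxidation afterwards. Electron-rich ynol ethers are prone to hydration and oligomerisation in the presence of cationic metal centres.
- Comparison: structurally more convergent; mechanistically a metal-templated (2+2+2) process against a metal-free thermal cascade; potentially shorter, but with the risk concentrated in one precursor that is hard to make and one step without close precedent for three ynol ethers.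

Alternative 3: The cut is the C1–C9b bond of ring B. In the forward sense heating 4-(4,6-dimethoxy-1-benzofuran-2-yl)-2,3-di(propan-2-yloxy)cyclobut-2-en-1-one A7 would open it to a dienylketene whose ketene carbon bonds to benzofuran C3, giving 7,9-dimethoxy-2,3-di(propan-2-yloxy)dibenzofuran-1-ol A6.
- In its favour: it belongs to the same pericyclic family as the chosen key step (4π opening, 6π closure) and installs all three ring B oxygens in one step with C1 as the only free hydroxyl.
- Where it is equal or better: it is intramolecular, so there is no bimolecular regiochemistry to control, and its reliability should be at least equal to that of step 7.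
- Against it here: the C2 and C3 oxygens carry the same isopropyl group although C2 must enter the dioxin and C3 must end as a free hydroxyl. The dioxin would again have to be closed from dibenzofuran oxygens onto a dihalogenated ring C, and the ring D ether remains unsolved.
- Comparison: structurally it addresses ring B where the chosen plan addresses ring D; mechanistically it is the closest relative of the chosen key step; in step count it is good for the dibenzofuran but expected to be worse overall for the same polarity reason as Alternative 1.

Key step: step 7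

Remarks on the chemistry and assumptions:
- Compounds 1, 9, 14, 21 and 24 are assumed to be commercial.
- Ring C is not derived from 3,4,5-trimethoxyphenol. That phenol has the right oxygen count after ortho-oxygenation, but it carries methyl groups on the two oxygens that must later be freed one after the other and a free hydroxyl where a methyl ether is wanted.
- In the ynol ether the central oxygen carries methoxymethyl, which directs the lithiation of step 4 and is removed by acid. The outer oxygen carries tri(propan-2-yl)silyl, which is removed by fluoride in the coupling flask.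
- The dioxin is not closed onto a preformed 1,2-dihalodibenzofuran. A regiodefined ortho-dihalide next to the very electron-rich ring A is hard to reach, and two unactivated couplings at doubly ortho-substituted carbons are less dependable than a substitution next to a formyl group followed by an intramolecular coupling. The furan is therefore closed after the dioxin.
- ArC stands for the 4,6-dimethoxy-2-(methoxymethoxy)-3-[tri(propan-2-yl)silyloxy]phenyl group.
- The (E) geometry of 10 and the racemic sp3 centre of 16 are transient and have no consequence for the target.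

## Route

Step 1
Reactants: 1 2-hydroxy-4,6-dimethoxybenzaldehyde
Product: 2 2,4-dimethoxy-6-(methoxymethoxy)benzaldehyde
Conditions: NaH, MOMCl, DMF, 0 °C to rt
Reagents that add atoms: chloromethyl methyl ether, COCCl
Why: O-alkylation of the sodium phenoxide (Williamson type) should be clean because the aldehyde cannot enolise. The acetal installed here later directs the lithiation and is the acid-labile mask of the central dioxin oxygen.

Step 2
Reactants: 2 2,4-dimethoxy-6-(methoxymethoxy)benzaldehyde
Product: 4 2,4-dimethoxy-6-(methoxymethoxy)phenol, via 2,4-dimethoxy-6-(methoxymethoxy)phenyl formate 3 (not isolated)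
Conditions: mCPBA, CH2Cl2, 0 °C to rt; then K2CO3 (cat.), MeOH, rt
Reagents that add atoms: 3-chloroperoxybenzoic acid, OOC(=O)c1cccc(Cl)c1
Why: Baeyer–Villiger (Dakin-type) oxidation: the trioxygenated aryl group migrates readily in the Criegee intermediate, and methanolysis of the aryl formate should give the phenol. The aldehyde carbon is thereby exchanged for the oxygen that becomes the outer dioxin oxygen.

Step 3
Reactants: 4 2,4-dimethoxy-6-(methoxymethoxy)phenol
Product: 5 [2,4-dimethoxy-6-(methoxymethoxy)phenoxy]tri(propan-2-yl)silane
Conditions: NaH, THF, 0 °C; then TIPSCl, rt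
Reagents that add atoms: chlorotri(propan-2-yl)silane, CC(C)[Si](Cl)(C(C)C)C(C)C
Why: Silylation of the sodium phenoxide should proceed despite the two ortho substituents. The bulky silyl ether has no acidic hydrogen, resists alkyllithiums, KH and heat, and is fluoride-labile, which allows unmasking in the coupling flask of step 12.

Step 4
Reactants: 5 [2,4-dimethoxy-6-(methoxymethoxy)phenoxy]tri(propan-2-yl)silane
Product: 8 4,6-dimethoxy-2-(methoxymethoxy)-3-[tri(propan-2-yl)silyloxy]phenol, via [3-lithio-4,6-dimethoxy-2-(methoxymethoxy)phenoxy]tri(propan-2-yl)silane 6 (not isolated), via dimethyl {4,6-dimethoxy-2-(methoxymethoxy)-3-[tri(propan-2-yl)silyloxy]phenyl}boronate 7 (not isolated)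
Conditions: n-BuLi, TMEDA, THF, −78 to 0 °C; B(OMe)3, −78 °C to rt; then AcOH, 30% H2O2, 0 °C to rt
Reagents that add atoms: hydrogen peroxide, OO
Why: Directed ortho-metalation: the chelating methoxymethoxy group, helped by the flanking methoxy group, should direct lithium to the CH between them rather than to the CH between the two methoxy groups. Borylation and oxidation under weakly acidic conditions should turn C–Li into C–OH without loss of the silyl ether.

Step 5
Reactants: 8 4,6-dimethoxy-2-(methoxymethoxy)-3-[tri(propan-2-yl)silyloxy]phenol; 9 trichloroethene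
Product: 10 {3-[(E)-1,2-dichloroethenoxy]-4,6-dimethoxy-2-(methoxymethoxy)phenoxy}tri(propan-2-yl)silane
Conditions: KH, THF, 0 °C; then Cl2C=CHCl, −40 °C to rt
Reagents that add atoms: none
Why: Base-induced loss of HCl from 9 gives dichloroethyne in the flask, and anti addition of the potassium phenoxide to it should give the (E)-1,2-dichlorovinyl ether. This is the standard entry to ynol ethers of hindered alcohols and phenols.

Step 6
Reactants: 10 {3-[(E)-1,2-dichloroethenoxy]-4,6-dimethoxy-2-(methoxymethoxy)phenoxy}tri(propan-2-yl)silane
Product: 13 [3-(ethynyloxy)-4,6-dimethoxy-2-(methoxymethoxy)phenoxy]tri(propan-2-yl)silane, via [3-(chloroethynyloxy)-4,6-dimethoxy-2-(methoxymethoxy)phenoxy]tri(propan-2-yl)silane 11 (not isolated), via lithium (ArC-oxy)ethynide 12 (not isolated)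
Conditions: n-BuLi (2.3 equiv), Et2O, −78 to −40 °C; then H2O, −78 °C
Reagents that add atoms: none
Why: Elimination of HCl by the first equivalent of base and chlorine–lithium exchange by the second should give the lithium acetylide, which is protonated cold to the terminal ynol ether. An aryl ynol ether has no β-hydrogen for retro-ene loss of ketene, but it is acid-sensitive and is used at once.

Step 7
Reactants: 13 [3-(ethynyloxy)-4,6-dimethoxy-2-(methoxymethoxy)phenoxy]tri(propan-2-yl)silane; 14 3-ethoxycyclobut-2-en-1-one
Product: 19 3-ethoxy-5-{4,6-dimethoxy-2-(methoxymethoxy)-3-[tri(propan-2-yl)silyloxy]phenoxy}phenol, via 3-ethoxybuta-1,3-dien-1-one 15 (not isolated), via 3-(ArC-oxy)-4-(1-ethoxyethenyl)cyclobut-2-en-1-one 16 (not isolated), via (3E)-3-(ArC-oxy)-5-ethoxyhexa-1,3,5-trien-1-one 17 (not isolated), via 3-(ArC-oxy)-5-ethoxycyclohexa-2,4-dien-1-one 18 (not isolated)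
Conditions: toluene, 80 °C (slow addition of 14), then 110 °C, sealed vessel under argon
Reagents that add atoms: none
Why: Heating opens 14 by 4π electrocyclic ring opening to vinylketene 15. The nucleophilic CH terminus of ynol ether 13 attacks the electrophilic ketene carbon, and regioselective (2+2) cycloaddition gives cyclobutenone 16, which forms the two C–C bonds to the former alkyne carbons. 16 opens again (4π) to dienylketene 17, and a thermal disrotatory 6π electrocyclisation re-joins the two ends of the four-carbon unit as the third C–C bond, giving dienone 18, which tautomerises to phenol 19; this closure is the mode by which ring D is formed. The closest known reaction type is the Danheiser benzannulation of cyclobutenones with alkoxy- and silyloxy-alkynes to resorcinol monoethers, of which an aryl ynol ether is a less electron-rich member. No stereocentre results, since the sp3 carbon of 16 is formed racemic and is lost on ring opening. The selectivity needed is the orientation of the ketene–alkyne union: the oxygen lone pair of 13 polarises the triple bond so that the CH carbon bonds to the ketene carbonyl carbon, which places the aryloxy group meta to both the new hydroxyl and the ethoxy group (a direct (4+2) union of the same polarity would give the same phenol). The diaryl ether oxygen already sits on ring C, so no C–O coupling at this doubly ortho-substituted oxygen is required. Slow addition of 14 keeps the ketene concentration low and should limit ketene dimerisation and acylation of 19.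

Step 8
Reactants: 19 3-ethoxy-5-{4,6-dimethoxy-2-(methoxymethoxy)-3-[tri(propan-2-yl)silyloxy]phenoxy}phenol
Product: 20 [3-(3-ethoxy-5-methoxyphenoxy)-4,6-dimethoxy-2-(methoxymethoxy)phenoxy]tri(propan-2-yl)silane
Conditions: MeI, K2CO3, acetone, 50 °C
Reagents that add atoms: iodomethane, CI
Why: O-methylation (Williamson) caps the unhindered ring D phenol so that it cannot compete as a nucleophile in step 12. The methyl ether leaves with the others in step 18.

Step 9
Reactants: 21 2,6-difluoro-4-methoxybenzaldehyde
Product: 22 2-fluoro-6-hydroxy-4-methoxybenzaldehyde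
Conditions: KOH, DMSO–H2O, 60 °C; then aq HCl
Reagents that add atoms: potassium hydroxide, [K+].[OH-]
Why: Nucleophilic aromatic substitution: both fluorides are ortho to the formyl group and equivalent, and the phenoxide formed after the first exchange deactivates the ring, so only one fluoride should be replaced.

Step 10
Reactants: 22 2-fluoro-6-hydroxy-4-methoxybenzaldehyde
Product: 23 2-fluoro-6-hydroxy-3-iodo-4-methoxybenzaldehyde
Conditions: NIS, CF3CO2H (cat.), MeCN, 0 °C to rt
Reagents that add atoms: N-iodosuccinimide, O=C1CCC(=O)N1I
Why: Electrophilic aromatic iodination: the position para to the hydroxyl and ortho to the methoxy group should be preferred over the position squeezed between hydroxyl and methoxy. The formyl group keeps the ring from taking up a second iodine.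

Step 11
Reactants: 23 2-fluoro-6-hydroxy-3-iodo-4-methoxybenzaldehyde; 24 (3,5-dimethoxyphenyl)boronic acid
Product: 25 6-(3,5-dimethoxyphenoxy)-2-fluoro-3-iodo-4-methoxybenzaldehyde
Conditions: Cu(OAc)2 (20 mol%), pyridine, 4 Å molecular sieves, CH2Cl2, O2 (1 atm), rt
Reagents that add atoms: none
Why: Chan–Lam coupling: copper-catalysed oxidative O-arylation at room temperature should attach ring A through oxygen while leaving the aryl iodide, the activated fluoride and the aldehyde untouched, which a substitution or Ullmann route would not.

Step 12
Reactants: 20 [3-(3-ethoxy-5-methoxyphenoxy)-4,6-dimethoxy-2-(methoxymethoxy)phenoxy]tri(propan-2-yl)silane; 25 6-(3,5-dimethoxyphenoxy)-2-fluoro-3-iodo-4-methoxybenzaldehyde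
Product: 27 6-(3,5-dimethoxyphenoxy)-2-[3-(3-ethoxy-5-methoxyphenoxy)-4,6-dimethoxy-2-(methoxymethoxy)phenoxy]-3-iodo-4-methoxybenzaldehyde, via cesium 3-(3-ethoxy-5-methoxyphenoxy)-4,6-dimethoxy-2-(methoxymethoxy)phenolate 26 (not isolated)
Conditions: CsF, DMF, 70 °C
Reagents that add atoms: none
Why: Fluoride cleaves the silyl ether to phenolate 26, which should displace the fluoride ortho to the formyl group by addition–elimination (SNAr). Only the outer oxygen is free at this point, so the orientation of the future dioxin is fixed here, and SNAr tolerates doubly ortho-substituted partners better than a metal-catalysed coupling.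

Step 13
Reactants: 27 6-(3,5-dimethoxyphenoxy)-2-[3-(3-ethoxy-5-methoxyphenoxy)-4,6-dimethoxy-2-(methoxymethoxy)phenoxy]-3-iodo-4-methoxybenzaldehyde
Product: 28 6-(3,5-dimethoxyphenoxy)-2-[3-(3-ethoxy-5-methoxyphenoxy)-2-hydroxy-4,6-dimethoxyphenoxy]-3-iodo-4-methoxybenzaldehyde
Conditions: HCl (cat.), MeOH–THF, 40 °C
Reagents that add atoms: none
Why: Acid-catalysed acetal exchange should free the central phenol. Methanol in excess traps the methoxymethyl cation as dimethoxymethane, which protects the electron-rich rings from alkylation, and aryl alkyl ethers, the iodide and the aldehyde are not affected.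

Step 14
Reactants: 28 6-(3,5-dimethoxyphenoxy)-2-[3-(3-ethoxy-5-methoxyphenoxy)-2-hydroxy-4,6-dimethoxyphenoxy]-3-iodo-4-methoxybenzaldehyde
Product: 29 2-(3,5-dimethoxyphenoxy)-6-(3-ethoxy-5-methoxyphenoxy)-4,7,9-trimethoxydibenzo[b,e][1,4]dioxine-1-carbaldehyde
Conditions: CuI (20 mol%), N,N-dimethylglycine (40 mol%), Cs2CO3, 1,4-dioxane, 90 °C
Reagents that add atoms: none
Why: Intramolecular Ullmann-type C–O coupling of the central phenol with the aryl iodide closes the six-membered dioxin, and intramolecularity should overcome the ortho substitution. A weakly polar solvent and moderate temperature are chosen so that the copper-mediated closure outruns any base-induced aryl migration between the two ring C oxygens.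

Step 15
Reactants: 29 2-(3,5-dimethoxyphenoxy)-6-(3-ethoxy-5-methoxyphenoxy)-4,7,9-trimethoxydibenzo[b,e][1,4]dioxine-1-carbaldehyde
Product: 31 2-(3,5-dimethoxyphenoxy)-6-(3-ethoxy-5-methoxyphenoxy)-4,7,9-trimethoxydibenzo[b,e][1,4]dioxin-1-ol, via 2-(3,5-dimethoxyphenoxy)-6-(3-ethoxy-5-methoxyphenoxy)-4,7,9-trimethoxydibenzo[b,e][1,4]dioxin-1-yl formate 30 (not isolated)
Conditions: mCPBA, CH2Cl2, 0 °C to rt; then K2CO3 (cat.), MeOH, rt
Reagents that add atoms: 3-chloroperoxybenzoic acid, OOC(=O)c1cccc(Cl)c1
Why: Baeyer–Villiger (Dakin-type) oxidation: the aldehyde is flanked by two aryloxy groups and has a para methoxy group, so aryl migration should be fast and outpace oxidation of the other electron-rich rings. The formyl group that served as activator is thereby turned into the C9b oxygen handle.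

Step 16
Reactants: 31 2-(3,5-dimethoxyphenoxy)-6-(3-ethoxy-5-methoxyphenoxy)-4,7,9-trimethoxydibenzo[b,e][1,4]dioxin-1-ol
Product: 32 2-(3,5-dimethoxyphenoxy)-6-(3-ethoxy-5-methoxyphenoxy)-4,7,9-trimethoxydibenzo[b,e][1,4]dioxin-1-yl trifluoromethanesulfonate
Conditions: Tf2O, pyridine, CH2Cl2, −20 to 0 °C
Reagents that add atoms: trifluoromethanesulfonic anhydride, O=S(=O)(OS(=O)(=O)C(F)(F)F)C(F)(F)F
Why: O-sulfonylation of the only free phenol should convert the C9b oxygen into a leaving group for palladium. The alkyl aryl ethers and the arenes do not react with the anhydride at this temperature in the presence of pyridine.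

Step 17
Reactants: 32 2-(3,5-dimethoxyphenoxy)-6-(3-ethoxy-5-methoxyphenoxy)-4,7,9-trimethoxydibenzo[b,e][1,4]dioxin-1-yl trifluoromethanesulfonate
Product: 33 hepta-O-alkyl target (target skeleton with methyl ethers on C3, C7, C9 and on both ring C hydroxyls, and ring D as 3-ethoxy-5-methoxyphenoxy)
Conditions: Pd(OAc)2 (10 mol%), PCy3·HBF4 (20 mol%), pivalic acid (30 mol%), K2CO3, N,N-dimethylacetamide, 120 °C
Reagents that add atoms: none
Why: Palladium-catalysed intramolecular direct arylation: oxidative addition of zerovalent palladium into the C–OTf bond, pivalate-assisted concerted metalation–deprotonation of ring A and reductive elimination should close the furan. The two ortho C–H bonds of ring A are equivalent and ring C offers no C–H within reach, so only one dibenzofuran can form.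

Step 18
Reactants: 33 hepta-O-alkyl target
Product: 34 target heptaphenol (CNP0256302.0)
Conditions: BBr3 (excess), CH2Cl2, −78 °C to rt; then MeOH, H2O
Reagents that add atoms: none
Why: Lewis acid-mediated ether cleavage: bromide attacks the alkyl carbon of each boron-complexed alkyl aryl ether, so the six methyl ethers and the ethyl ether should all be cleaved. The diaryl ether, dioxin and furan C–O bonds join two sp2 carbons and cannot be cleaved in this way.

## Compound list

1 | 2-hydroxy-4,6-dimethoxybenzaldehyde | O=Cc1c(O)cc(OC)cc1OC | starting material
2 | 2,4-dimethoxy-6-(methoxymethoxy)benzaldehyde | O=Cc1c(OCOC)cc(OC)cc1OC | intermediate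
3 | 2,4-dimethoxy-6-(methoxymethoxy)phenyl formate | O=COc1c(OCOC)cc(OC)cc1OC | intermediate (not isolated)
4 | 2,4-dimethoxy-6-(methoxymethoxy)phenol | Oc1c(OCOC)cc(OC)cc1OC | intermediate
5 | [2,4-dimethoxy-6-(methoxymethoxy)phenoxy]tri(propan-2-yl)silane | CC(C)[Si](Oc1c(OCOC)cc(OC)cc1OC)(C(C)C)C(C)C | intermediate
6 | [3-lithio-4,6-dimethoxy-2-(methoxymethoxy)phenoxy]tri(propan-2-yl)silane | CC(C)[Si](Oc1c(OCOC)c([Li])c(OC)cc1OC)(C(C)C)C(C)C | intermediate (not isolated)
7 | dimethyl {4,6-dimethoxy-2-(methoxymethoxy)-3-[tri(propan-2-yl)silyloxy]phenyl}boronate | CC(C)[Si](Oc1c(OCOC)c(B(OC)OC)c(OC)cc1OC)(C(C)C)C(C)C | intermediate (not isolated)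
8 | 4,6-dimethoxy-2-(methoxymethoxy)-3-[tri(propan-2-yl)silyloxy]phenol | CC(C)[Si](Oc1c(OCOC)c(O)c(OC)cc1OC)(C(C)C)C(C)C | intermediate
9 | trichloroethene | ClC=C(Cl)Cl | starting material
10 | {3-[(E)-1,2-dichloroethenoxy]-4,6-dimethoxy-2-(methoxymethoxy)phenoxy}tri(propan-2-yl)silane | Cl/C=C(/Cl)Oc1c(OCOC)c(O[Si](C(C)C)(C(C)C)C(C)C)c(OC)cc1OC | intermediate
11 | [3-(chloroethynyloxy)-4,6-dimethoxy-2-(methoxymethoxy)phenoxy]tri(propan-2-yl)silane | ClC#COc1c(OCOC)c(O[Si](C(C)C)(C(C)C)C(C)C)c(OC)cc1OC | intermediate (not isolated)
12 | lithium (ArC-oxy)ethynide, the lithium acetylide of 13 | [Li]C#COc1c(OCOC)c(O[Si](C(C)C)(C(C)C)C(C)C)c(OC)cc1OC | intermediate (not isolated)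
13 | [3-(ethynyloxy)-4,6-dimethoxy-2-(methoxymethoxy)phenoxy]tri(propan-2-yl)silane | C#COc1c(OCOC)c(O[Si](C(C)C)(C(C)C)C(C)C)c(OC)cc1OC | intermediate
14 | 3-ethoxycyclobut-2-en-1-one | CCOC1=CC(=O)C1 | starting material
15 | 3-ethoxybuta-1,3-dien-1-one | CCOC(=C)C=C=O | intermediate (not isolated)
16 | 3-(ArC-oxy)-4-(1-ethoxyethenyl)cyclobut-2-en-1-one (racemic) | C=C(OCC)C1C(=O)C=C1Oc1c(OCOC)c(O[Si](C(C)C)(C(C)C)C(C)C)c(OC)cc1OC | intermediate (not isolated)
17 | (3E)-3-(ArC-oxy)-5-ethoxyhexa-1,3,5-trien-1-one (ketene and ethoxyvinyl groups cis) | O=C=C/C(Oc1c(OCOC)c(O[Si](C(C)C)(C(C)C)C(C)C)c(OC)cc1OC)=C\C(OCC)=C | intermediate (not isolated)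
18 | 3-(ArC-oxy)-5-ethoxycyclohexa-2,4-dien-1-one | O=C1C=C(Oc2c(OCOC)c(O[Si](C(C)C)(C(C)C)C(C)C)c(OC)cc2OC)C=C(OCC)C1 | intermediate (not isolated)
19 | 3-ethoxy-5-{4,6-dimethoxy-2-(methoxymethoxy)-3-[tri(propan-2-yl)silyloxy]phenoxy}phenol | CCOc1cc(O)cc(Oc2c(OCOC)c(O[Si](C(C)C)(C(C)C)C(C)C)c(OC)cc2OC)c1 | intermediate
20 | [3-(3-ethoxy-5-methoxyphenoxy)-4,6-dimethoxy-2-(methoxymethoxy)phenoxy]tri(propan-2-yl)silane | CCOc1cc(OC)cc(Oc2c(OCOC)c(O[Si](C(C)C)(C(C)C)C(C)C)c(OC)cc2OC)c1 | intermediate
21 | 2,6-difluoro-4-methoxybenzaldehyde | COc1cc(F)c(C=O)c(F)c1 | starting material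
22 | 2-fluoro-6-hydroxy-4-methoxybenzaldehyde | COc1cc(O)c(C=O)c(F)c1 | intermediate
23 | 2-fluoro-6-hydroxy-3-iodo-4-methoxybenzaldehyde | COc1cc(O)c(C=O)c(F)c1I | intermediate
24 | (3,5-dimethoxyphenyl)boronic acid | COc1cc(OC)cc(B(O)O)c1 | starting material
25 | 6-(3,5-dimethoxyphenoxy)-2-fluoro-3-iodo-4-methoxybenzaldehyde | COc1cc(Oc2cc(OC)cc(OC)c2)c(C=O)c(F)c1I | intermediate
26 | cesium 3-(3-ethoxy-5-methoxyphenoxy)-4,6-dimethoxy-2-(methoxymethoxy)phenolate | [Cs+].[O-]c1c(OCOC)c(Oc2cc(OCC)cc(OC)c2)c(OC)cc1OC | intermediate (not isolated)
27 | 6-(3,5-dimethoxyphenoxy)-2-[3-(3-ethoxy-5-methoxyphenoxy)-4,6-dimethoxy-2-(methoxymethoxy)phenoxy]-3-iodo-4-methoxybenzaldehyde | COc1cc(Oc2cc(OC)cc(OC)c2)c(C=O)c(Oc2c(OCOC)c(Oc3cc(OCC)cc(OC)c3)c(OC)cc2OC)c1I | intermediate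
28 | 6-(3,5-dimethoxyphenoxy)-2-[3-(3-ethoxy-5-methoxyphenoxy)-2-hydroxy-4,6-dimethoxyphenoxy]-3-iodo-4-methoxybenzaldehyde | COc1cc(Oc2cc(OC)cc(OC)c2)c(C=O)c(Oc2c(O)c(Oc3cc(OCC)cc(OC)c3)c(OC)cc2OC)c1I | intermediate
29 | 2-(3,5-dimethoxyphenoxy)-6-(3-ethoxy-5-methoxyphenoxy)-4,7,9-trimethoxydibenzo[b,e][1,4]dioxine-1-carbaldehyde | O=Cc1c(Oc2cc(OC)cc(OC)c2)cc(OC)c2Oc3c(Oc4cc(OCC)cc(OC)c4)c(OC)cc(OC)c3Oc12 | intermediate
30 | 2-(3,5-dimethoxyphenoxy)-6-(3-ethoxy-5-methoxyphenoxy)-4,7,9-trimethoxydibenzo[b,e][1,4]dioxin-1-yl formate | O=COc1c(Oc2cc(OC)cc(OC)c2)cc(OC)c2Oc3c(Oc4cc(OCC)cc(OC)c4)c(OC)cc(OC)c3Oc12 | intermediate (not isolated)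
31 | 2-(3,5-dimethoxyphenoxy)-6-(3-ethoxy-5-methoxyphenoxy)-4,7,9-trimethoxydibenzo[b,e][1,4]dioxin-1-ol | Oc1c(Oc2cc(OC)cc(OC)c2)cc(OC)c2Oc3c(Oc4cc(OCC)cc(OC)c4)c(OC)cc(OC)c3Oc12 | intermediate
32 | 2-(3,5-dimethoxyphenoxy)-6-(3-ethoxy-5-methoxyphenoxy)-4,7,9-trimethoxydibenzo[b,e][1,4]dioxin-1-yl trifluoromethanesulfonate | O=S(=O)(Oc1c(Oc2cc(OC)cc(OC)c2)cc(OC)c2Oc3c(Oc4cc(OCC)cc(OC)c4)c(OC)cc(OC)c3Oc12)C(F)(F)F | intermediate
33 | hepta-O-alkyl target: the target skeleton with methoxy groups on C3, C7 and C9 of the dibenzofuran and on both ring C hydroxyl positions, and ring D as 3-ethoxy-5-methoxyphenoxy | COc1cc2oc3cc(OC)cc(OC)c3c2c5Oc4c(OC)cc(OC)c(Oc6cc(OCC)cc(OC)c6)c4Oc15 | intermediate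
34 | target heptaphenol CNP0256302.0: dibenzofuran (OH on C3, C7, C9) fused at C1/C2 through a 1,4-dioxin to ring C (two OH), which bears a 3,5-dihydroxyphenoxy group next to the central dioxin oxygen | Oc1cc(O)cc(Oc2c(O)cc(O)c3c2Oc2c(O)cc4oc5cc(O)cc(O)c5c4c2O3)c1 | target

## Step count and least certain steps

Total step count: 18. Longest linear sequence: 15 steps (steps 1 to 8 and 12 to 18); the three-step branch (steps 9 to 11) supplies 25.

Step 7 (key step). The most likely failure is that the ketene–alkyne cycloaddition is too slow, because an aryloxy alkyne is less electron-rich than an alkoxy alkyne. In that case dimerisation of the vinylketene, thermal oligomerisation of the ynol ether and acylation of the product phenol by ketene would take over. Fallback: abandon the ring construction and make the ether by C–O coupling. Phenol 8 is coupled with (3-ethoxy-5-methoxyphenyl)boronic acid F1 under Chan–Lam conditions (Cu(OAc)2, pyridine, air, CH2Cl2, rt), which are mild enough for the silyl ether and known for doubly ortho-substituted phenols. This sets out from 8 and returns to the route at 20.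

Step 12. The most likely failure is steric retardation of the addition step, since the fluoride is flanked by the large iodine and the formyl group and the phenolate is itself doubly ortho-substituted. Slow substitution would let the phenolate attack the aldehyde or exchange the ring A aryloxy group instead. Fallback: use a smaller closing halogen, so that the substitution site is less crowded and the later closure runs on an aryl bromide. 22 is brominated with NBS to 3-bromo-2-fluoro-6-hydroxy-4-methoxybenzaldehyde F2, which is coupled with 24 as in step 11 to 3-bromo-6-(3,5-dimethoxyphenoxy)-2-fluoro-4-methoxybenzaldehyde F3. Reaction of F3 with 20 and CsF gives the bromo analogue of 27 F4, acid removes the acetal to give the bromo analogue of 28 F5, and copper-catalysed closure at 110 °C gives 29. This sets out from 22 and 20 and returns at 29.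

Step 14. The most likely failure is migration of ring B from the outer to the central ring C oxygen (a Smiles-type ipso substitution at C1, which is activated by the ortho formyl group) before the copper-mediated closure. That would scramble the orientation of the dioxin; loss of iodine by reduction is a second possibility. Fallback: remove the activation before the phenolate is generated. 27 is treated with HC(OMe)3 and TsOH in MeOH, which cleaves the methoxymethyl ether and converts the aldehyde into its acetal, giving the dimethyl acetal of 28 F6. Copper-catalysed closure then gives the dimethyl acetal of 29 F7, and aqueous HCl in THF releases 29. This sets out from 27 and returns at 29.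

Step 17. The most likely failure is slow oxidative addition at a triflate flanked by two aryloxy groups on a very electron-rich ring, so that base-induced S–O cleavage returns phenol 31. Fallback: use the carbon of the aldehyde as the leaving group. 29 is oxidised (NaClO2, NaH2PO4, 2-methylbut-2-ene, t-BuOH–H2O; Pinnick oxidation) to the carboxylic acid corresponding to 29 F8. Intramolecular decarboxylative C–H arylation (Pd(O2CCF3)2, Ag2CO3, DMSO–dioxane, 150 °C) then closes the furan; this reaction is known for 2-aryloxybenzoic acids and is favoured by two ortho oxygen substituents. This sets out from 29 and returns at 33.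

Further compounds
F1 | step 7 | (3-ethoxy-5-methoxyphenyl)boronic acid | CCOc1cc(OC)cc(B(O)O)c1
F2 | step 12 | 3-bromo-2-fluoro-6-hydroxy-4-methoxybenzaldehyde | COc1cc(O)c(C=O)c(F)c1Br
F3 | step 12 | 3-bromo-6-(3,5-dimethoxyphenoxy)-2-fluoro-4-methoxybenzaldehyde | COc1cc(Oc2cc(OC)cc(OC)c2)c(C=O)c(F)c1Br
F4 | step 12 | 3-bromo-6-(3,5-dimethoxyphenoxy)-2-[3-(3-ethoxy-5-methoxyphenoxy)-4,6-dimethoxy-2-(methoxymethoxy)phenoxy]-4-methoxybenzaldehyde (bromo analogue of 27) | COc1cc(Oc2cc(OC)cc(OC)c2)c(C=O)c(Oc2c(OCOC)c(Oc3cc(OCC)cc(OC)c3)c(OC)cc2OC)c1Br
F5 | step 12 | 3-bromo-6-(3,5-dimethoxyphenoxy)-2-[3-(3-ethoxy-5-methoxyphenoxy)-2-hydroxy-4,6-dimethoxyphenoxy]-4-methoxybenzaldehyde (bromo analogue of 28) | COc1cc(Oc2cc(OC)cc(OC)c2)c(C=O)c(Oc2c(O)c(Oc3cc(OCC)cc(OC)c3)c(OC)cc2OC)c1Br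
F6 | step 14 | 2-[2-(dimethoxymethyl)-3-(3,5-dimethoxyphenoxy)-6-iodo-5-methoxyphenoxy]-6-(3-ethoxy-5-methoxyphenoxy)-3,5-dimethoxyphenol (dimethyl acetal of 28) | COc1cc(Oc2cc(OC)cc(OC)c2)c(C(OC)OC)c(Oc2c(O)c(Oc3cc(OCC)cc(OC)c3)c(OC)cc2OC)c1I
F7 | step 14 | 1-(dimethoxymethyl)-2-(3,5-dimethoxyphenoxy)-6-(3-ethoxy-5-methoxyphenoxy)-4,7,9-trimethoxydibenzo[b,e][1,4]dioxine (dimethyl acetal of 29) | COC(OC)c1c(Oc2cc(OC)cc(OC)c2)cc(OC)c2Oc3c(Oc4cc(OCC)cc(OC)c4)c(OC)cc(OC)c3Oc12
F8 | step 17 | 2-(3,5-dimethoxyphenoxy)-6-(3-ethoxy-5-methoxyphenoxy)-4,7,9-trimethoxydibenzo[b,e][1,4]dioxine-1-carboxylic acid | OC(=O)c1c(Oc2cc(OC)cc(OC)c2)cc(OC)c2Oc3c(Oc4cc(OCC)cc(OC)c4)c(OC)cc(OC)c3Oc12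
A1 | alternative 1 | 3,7,9-trimethoxydibenzofuran-2-ol | COc1cc(OC)c2c(c1)oc1cc(OC)c(O)cc12
A2 | alternative 1 | 2-methoxy-1,4-benzoquinone | COC1=CC(=O)C=CC1=O
A3 | alternative 1 | 1,3,5-trimethoxybenzene | COc1cc(OC)cc(OC)c1
A4 | alternative 2 | hexa-O-methyl target skeleton with benzyldimethylsilyl on C3 of ring B in place of the hydroxyl | COc1cc(OC)cc(Oc2c(OC)cc(OC)c3c2Oc2c([Si](C)(C)Cc4ccccc4)cc4oc5cc(OC)cc(OC)c5c4c2O3)c1
A5 | alternative 2 | triyne: 3,5-dimethoxyphenyl ether of a ring C whose central oxygen carries a (benzyldimethylsilyl)ethynyl group and whose outer oxygen carries a [2-(ethynyloxy)-4,6-dimethoxyphenyl]ethynyl group | COc1cc(OC)cc(Oc2c(OC)cc(OC)c(OC#Cc3c(OC#C)cc(OC)cc3OC)c2OC#C[Si](C)(C)Cc2ccccc2)c1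
A6 | alternative 3 | 7,9-dimethoxy-2,3-di(propan-2-yloxy)dibenzofuran-1-ol | COc1cc(OC)c2c(c1)oc1cc(OC(C)C)c(OC(C)C)c(O)c12
A7 | alternative 3 | 4-(4,6-dimethoxy-1-benzofuran-2-yl)-2,3-di(propan-2-yloxy)cyclobut-2-en-1-one | O=C1C(OC(C)C)=C(OC(C)C)C1c1cc2c(OC)cc(OC)cc2o1
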